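## Retrosynthetic overview

- The three oxygens of the tetralone half are installed last, in relay. C7–OH comes from C7–Br by Cu-catalysed hydroxylation. C8–OH comes from C8–H by a new Cu/imine-directed C–H hydroxylation, which is the key step. C1=O comes from the benzylic CH2 by aerobic C–H oxidation.
- The stereocentre is set one stage earlier by asymmetric hydrogenation of a 1-aryl-3,4-dihydronaphthalene.
- The aryl–C4 bond comes from a naphthyl Grignard reagent and 6-bromo-1-tetralone, followed by dehydration.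
- No ring is built. Both bicycles are bought (5-methoxy-1-naphthol and 6-bromo-1-tetralone).

Assumption: the sense of induction of the Ir catalyst is fixed by a test run, and the ligand enantiomer that gives the drawn configuration is used.

## Route

Step 1
Reactants: 1 5-methoxynaphthalen-1-ol
Product: 3 4-bromo-5-methoxynaphthalen-1-yl benzenesulfonate, via bromonaphthol 2 (not isolated)
Conditions: NBS (1.02 equiv), MeCN, -10 to 0 °C; then PhSO2Cl, Et3N, DMAP (cat.), 0 °C to rt, same flask
Reagents that add atoms: N-bromosuccinimide O=C1CCC(=O)N1Br; benzenesulfonyl chloride O=S(=O)(Cl)c1ccccc1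
Why: Electrophilic aromatic bromination goes para to the free OH, the strongest donor, at the α-position, and O-sulfonylation then masks the naphthol as an electron-poor ester with no benzylic C–H that tolerates Grignard formation and all later oxidations.

Step 2
Reactants: 3 4-bromo-5-methoxynaphthalen-1-yl benzenesulfonate; 4 6-bromo-3,4-dihydronaphthalen-1(2H)-one
Product: 7 4-(6-bromo-3,4-dihydronaphthalen-1-yl)-5-methoxynaphthalen-1-yl benzenesulfonate, via aryl Grignard 5 (not isolated), via tertiary alcohol 6 (not isolated)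
Conditions: Mg, LiCl, THF, 0 to 25 °C; cannulate onto 4 + LaCl3·2LiCl, THF, 0 °C to rt; 1 M HCl; crude 6, p-TsOH (5 mol%), toluene, 70 °C
Reagents that add atoms: none
Why: LiCl-mediated Mg insertion gives a regiodefined Grignard reagent, La(III) suppresses enolisation in the 1,2-addition to the tetralone (whose aryl bromide is inert), and acid-catalysed E1 dehydration of the bis-benzylic alcohol gives the trisubstituted olefin.

Step 3
Reactants: 7 4-(6-bromo-3,4-dihydronaphthalen-1-yl)-5-methoxynaphthalen-1-yl benzenesulfonate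
Product: 8 (R)-4-(6-bromo-1,2,3,4-tetrahydronaphthalen-1-yl)-5-methoxynaphthalen-1-yl benzenesulfonate
Conditions: [Ir(cod)(chiral phosphinite-oxazoline N,P ligand)]BArF (2 mol%), H2 (50 bar), CH2Cl2, 45 °C
Reagents that add atoms: none
Why: This is an Ir–N,P asymmetric hydrogenation of an unfunctionalised 1-aryl-3,4-dihydronaphthalene in which rotation about the aryl–vinyl axis is fast at 45 °C, so both rotamers funnel through the catalyst-matched face and set the only stereocentre (R here, the same spatial arrangement that is called S once C1 carries oxygen).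

Step 4
Reactants: 8 (R)-4-(6-bromo-1,2,3,4-tetrahydronaphthalen-1-yl)-5-methoxynaphthalen-1-yl benzenesulfonate
Product: 9 4-[(1S)-6-bromo-4-oxo-1,2,3,4-tetrahydronaphthalen-1-yl]-5-methoxynaphthalen-1-yl benzenesulfonate
Conditions: NHPI (20 mol%), Co(OAc)2·4H2O (1 mol%), O2 (1 atm), MeCN/EtOAc, 45 °C
Reagents that add atoms: dioxygen O=O
Why: In this NHPI/Co aerobic benzylic oxidation (H-atom abstraction by the phthalimide N-oxyl radical) the open secondary C–H2 reacts, because the tertiary diaryl C–H is pseudo-equatorial, lies in the naphthalene plane and is buried against the peri-OMe, and the sulfonate and bromide make both arenes too electron-poor for electron-transfer damage, so the stereocentre is kept.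

Step 5
Reactants: 9 4-[(1S)-6-bromo-4-oxo-1,2,3,4-tetrahydronaphthalen-1-yl]-5-methoxynaphthalen-1-yl benzenesulfonate
Product: 12 4-[(1S)-6-bromo-5-hydroxy-4-oxo-1,2,3,4-tetrahydronaphthalen-1-yl]-5-methoxynaphthalen-1-yl benzenesulfonate, via picolyl imine 10 (not isolated), via hydroxylated imine 11 (not isolated)
Conditions: 2-(aminomethyl)pyridine (1.5 equiv), p-TsOH (5 mol%), 4 Å MS, toluene, 80 °C; then Cu(NO3)2·3H2O (1.2 equiv), acetone/THF, 35% H2O2 (5 equiv), rt; then aq Na4EDTA, 1 M HCl/THF, rt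
Reagents that add atoms: hydrogen peroxide OO
Why: Proposed new method: one-pot imine-tethered Cu(II)/H2O2 hydroxylation of the C8–H of a tetralone, in which 2-picolylamine condenses with C1=O to the E-imine 10 whose imine and pyridine nitrogens chelate Cu(II) next to C8–H, H2O2 gives a Cu(II)–OOH that delivers oxygen to the γ-carbon C8 through a six-membered transition state (the other γ-C–H at C3 lies on the far side of the C=N bond and C4–H is out of reach, so the stereocentre is untouched), and acid hydrolysis of the Cu-bound phenolate imine 11 returns the ketone; the closest known reaction type is the Schönecker-type Cu/picolylimine-directed γ-C–H hydroxylation of steroid ketones and the Cu/H2O2 ortho-hydroxylation of benzophenone imines, not yet shown on a cyclic aryl alkyl ketone or next to a halogen, and it is chosen because acidic Pd or Ru/hypervalent-iodine hydroxylations would oxidise the methoxynaphthalene and aerobic Pd(II) would dehydrogenate the tetralone to a naphthol.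

Step 6
Reactants: 12 4-[(1S)-6-bromo-5-hydroxy-4-oxo-1,2,3,4-tetrahydronaphthalen-1-yl]-5-methoxynaphthalen-1-yl benzenesulfonate
Product: 14 (4S)-7,8-dihydroxy-4-(4-hydroxy-8-methoxynaphthalen-1-yl)-3,4-dihydronaphthalen-1(2H)-one, via catechol besylate 13 (not isolated)
Conditions: CuI (10 mol%), N,N'-bis(4-hydroxy-2,6-dimethylphenyl)oxalamide (10 mol%), LiOH·H2O (8 equiv), Na ascorbate (20 mol%), degassed DMSO/H2O 4:1, Ar, 80 °C then 100 °C; 1 M HCl
Reagents that add atoms: lithium hydroxide [Li+].[OH-]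
Why: The Ullmann-type Cu-catalysed hydroxylation of the aryl bromide is helped by the chelating ortho-phenoxide, hydroxide then cleaves the aryl sulfonate at sulfur, the methyl ether is inert, and strict exclusion of O2 prevents the catechol to o-quinone to quinone methide path that would racemise C4.

## Compound list

1 | 5-methoxynaphthalen-1-ol | COc1cccc2c(O)cccc12 | starting material
2 | 4-bromo-5-methoxynaphthalen-1-ol | COc1cccc2c(O)ccc(Br)c12 | intermediate
3 | 4-bromo-5-methoxynaphthalen-1-yl benzenesulfonate | COc1cccc2c(OS(=O)(=O)c3ccccc3)ccc(Br)c12 | intermediate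
4 | 6-bromo-3,4-dihydronaphthalen-1(2H)-one | O=C1CCCc2cc(Br)ccc12 | starting material
5 | [4-(benzenesulfonyloxy)-8-methoxynaphthalen-1-yl]magnesium bromide (LiCl complex) | COc1cccc2c(OS(=O)(=O)c3ccccc3)ccc([Mg]Br)c12 | intermediate
6 | 4-(6-bromo-1-hydroxy-1,2,3,4-tetrahydronaphthalen-1-yl)-5-methoxynaphthalen-1-yl benzenesulfonate (racemic) | COc1cccc2c(OS(=O)(=O)c3ccccc3)ccc(C3(O)CCCc4cc(Br)ccc43)c12 | intermediate
7 | 4-(6-bromo-3,4-dihydronaphthalen-1-yl)-5-methoxynaphthalen-1-yl benzenesulfonate | COc1cccc2c(OS(=O)(=O)c3ccccc3)ccc(C3=CCCc4cc(Br)ccc43)c12 | intermediate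
8 | (R)-4-(6-bromo-1,2,3,4-tetrahydronaphthalen-1-yl)-5-methoxynaphthalen-1-yl benzenesulfonate | COc1cccc2c(OS(=O)(=O)c3ccccc3)ccc([C@@H]3CCCc4c3ccc(Br)c4)c12 | intermediate
9 | 4-[(1S)-6-bromo-4-oxo-1,2,3,4-tetrahydronaphthalen-1-yl]-5-methoxynaphthalen-1-yl benzenesulfonate | COc1cccc2c(OS(=O)(=O)c3ccccc3)ccc([C@@H]3CCC(=O)c4c3ccc(Br)c4)c12 | intermediate
10 | 4-[(1R,4E)-6-bromo-4-{[(pyridin-2-yl)methyl]imino}-1,2,3,4-tetrahydronaphthalen-1-yl]-5-methoxynaphthalen-1-yl benzenesulfonate | COc1cccc2c(OS(=O)(=O)c3ccccc3)ccc([C@@H]3CC/C(=N\Cc4ccccn4)c4c3ccc(Br)c4)c12 | intermediate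
11 | 4-[(1S,4E)-6-bromo-5-hydroxy-4-{[(pyridin-2-yl)methyl]imino}-1,2,3,4-tetrahydronaphthalen-1-yl]-5-methoxynaphthalen-1-yl benzenesulfonate (Cu(II)-bound in the flask) | COc1cccc2c(OS(=O)(=O)c3ccccc3)ccc([C@@H]3CC/C(=N\Cc4ccccn4)c4c3ccc(Br)c4O)c12 | intermediate
12 | 4-[(1S)-6-bromo-5-hydroxy-4-oxo-1,2,3,4-tetrahydronaphthalen-1-yl]-5-methoxynaphthalen-1-yl benzenesulfonate | COc1cccc2c(OS(=O)(=O)c3ccccc3)ccc([C@@H]3CCC(=O)c4c3ccc(Br)c4O)c12 | intermediate
13 | 4-[(1S)-5,6-dihydroxy-4-oxo-1,2,3,4-tetrahydronaphthalen-1-yl]-5-methoxynaphthalen-1-yl benzenesulfonate | COc1cccc2c(OS(=O)(=O)c3ccccc3)ccc([C@@H]3CCC(=O)c4c3ccc(O)c4O)c12 | intermediate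
14 | (4S)-7,8-dihydroxy-4-(4-hydroxy-8-methoxynaphthalen-1-yl)-3,4-dihydronaphthalen-1(2H)-one | COc1cccc2c(O)ccc([C@@H]3CCC(=O)c4c3ccc(O)c4O)c12 | target

Total step count: 6. Longest linear sequence: 6 (1 to 14).

## Steps most likely to fail

**Step 5 (the new hydroxylation).**
- Risk: C8–H is electron-poor and flanked by bromine, and imine formation on the tetralone may be slow.
- Fallback (known chemistry), from 9 back to 12: Condensation with NH2OH·HCl/pyridine gives the (E)-oxime F6. Pd(OAc)2/PhI(OAc)2 in AcOH/Ac2O acetylates the oxime in situ and carries out the oxime-ester-directed ortho C–H acetoxylation, giving the 8-acetoxy O-acetyl oxime F7. NaHSO3 in aqueous EtOH at 80 °C frees the carbonyl as the 8-acetoxy ketone F8. K2CO3/MeOH at 0 °C then removes the acetate to give 12.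

**Step 4 (site-selective benzylic oxidation).**
- Risk: attack at the tertiary C–H, at the OMe group or on the naphthalene.
- Fallback, from 8 back to 9: Cu(I)/bathophenanthroline with NFSI performs a radical-relay C–H fluorination in which the bulky sulfonimidyl radical takes only the unhindered secondary benzylic hydrogen. This gives the benzylic fluoride F4. Solvolysis in HFIP/H2O gives the benzylic alcohol F5 as a mixture of carbinol epimers. Dess–Martin oxidation converges both epimers on 9.

**Step 3 (asymmetric hydrogenation).**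
- Risk: the olefin is hindered and slow rotamer exchange may erode conversion or ee.
- Fallback, from 7 back to 8: KOH in MeOH/THF frees the naphthol olefin F1. A chiral phosphoric acid (TRIP type, 5 mol%) protonates the olefin to the para-quinone methide F2, and a Hantzsch ester delivers hydride to one face to give the naphthol tetralin F3. PhSO2Cl/Et3N then returns 8.

Further compounds
F1 | step 3 | 4-(6-bromo-3,4-dihydronaphthalen-1-yl)-5-methoxynaphthalen-1-ol | COc1cccc2c(O)ccc(C3=CCCc4cc(Br)ccc43)c12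
F2 | step 3 | 4-(6-bromo-3,4-dihydronaphthalen-1(2H)-ylidene)-5-methoxynaphthalen-1(4H)-one | COc1cccc2C(=O)C=CC(=C3CCCc4cc(Br)ccc43)c12
F3 | step 3 | (R)-4-(6-bromo-1,2,3,4-tetrahydronaphthalen-1-yl)-5-methoxynaphthalen-1-ol | COc1cccc2c(O)ccc([C@@H]3CCCc4c3ccc(Br)c4)c12
F4 | step 4 | 4-[(1S)-6-bromo-4-fluoro-1,2,3,4-tetrahydronaphthalen-1-yl]-5-methoxynaphthalen-1-yl benzenesulfonate (C4 epimers) | COc1cccc2c(OS(=O)(=O)c3ccccc3)ccc([C@@H]3CCC(F)c4c3ccc(Br)c4)c12
F5 | step 4 | 4-[(1R)-6-bromo-4-hydroxy-1,2,3,4-tetrahydronaphthalen-1-yl]-5-methoxynaphthalen-1-yl benzenesulfonate (C4 epimers) | COc1cccc2c(OS(=O)(=O)c3ccccc3)ccc([C@@H]3CCC(O)c4c3ccc(Br)c4)c12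
F6 | step 5 | 4-[(1R,4E)-6-bromo-4-(hydroxyimino)-1,2,3,4-tetrahydronaphthalen-1-yl]-5-methoxynaphthalen-1-yl benzenesulfonate | COc1cccc2c(OS(=O)(=O)c3ccccc3)ccc([C@@H]3CC/C(=N\O)c4c3ccc(Br)c4)c12
F7 | step 5 | 4-[(1S,4E)-5-acetoxy-4-(acetoxyimino)-6-bromo-1,2,3,4-tetrahydronaphthalen-1-yl]-5-methoxynaphthalen-1-yl benzenesulfonate | COc1cccc2c(OS(=O)(=O)c3ccccc3)ccc([C@@H]3CC/C(=N\OC(C)=O)c4c3ccc(Br)c4OC(C)=O)c12
F8 | step 5 | 4-[(1S)-5-acetoxy-6-bromo-4-oxo-1,2,3,4-tetrahydronaphthalen-1-yl]-5-methoxynaphthalen-1-yl benzenesulfonate | COc1cccc2c(OS(=O)(=O)c3ccccc3)ccc([C@@H]3CCC(=O)c4c3ccc(Br)c4OC(C)=O)c12
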